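**Retrosynthetic overview**
1. Target ⇒ its 8-O-benzyl ether (hydrogenolysis) ⇒ 8-benzyloxy-5,6,7,4'-tetramethoxyflavone (C3–O bond by epoxidation and isomerisation).
2. Flavone ⇒ 2'-hydroxychalcone (O1–C2 closure and dehydrogenation with I2/DMSO).
3. Chalcone ⇒ 3-benzyloxy-2-hydroxy-4,5,6-trimethoxyacetophenone + 4-methoxybenzaldehyde (Cα=Cβ by Claisen–Schmidt aldol condensation, the fragment-joining step).
4. Acetophenone ⇒ 3,4,5-trimethoxyphenol MOM ether. The future 8-oxygen comes from ortho-lithiation, borylation and oxidation. The acetyl group comes from bromination, Br/Li exchange and a Weinreb amide.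
5. Ring order: both benzene rings are bought. Only the pyranone C ring is built, after the aldol step.

Assumption: the target (C19H18O8) has no stereocentre or stereogenic axis. It is achiral, so no enantioselective step is needed. The only stereo-element on the way is the E-alkene of the chalcone, which is consumed.

**Step 1**
Reactants: 1 3,4,5-trimethoxyphenol
Product: 2 1,2,3-trimethoxy-5-(methoxymethoxy)benzene
Conditions: MOMCl (1.3 equiv), i-Pr2NEt (1.8 equiv), CH2Cl2, 0 °C → rt
Reagents that add atoms: chloromethyl methyl ether, COCCl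
Why: O-alkylation of the phenol (Williamson-type, via the oxocarbenium ion) installs a base-stable protecting group that is also a strong ortho-directing group, and no stereocentre is formed.

**Step 2**
Reactants: 2 1,2,3-trimethoxy-5-(methoxymethoxy)benzene
Product: 5 2,3,4-trimethoxy-6-(methoxymethoxy)phenol, via aryllithium 3 (not isolated), via dimethyl arylboronate 4 (not isolated)
Conditions: n-BuLi (1.2 equiv), THF, 0 °C, 1 h; B(OMe)3 (2 equiv), −78 °C → rt; AcOH, 30% H2O2, 0 °C → rt
Reagents that add atoms: hydrogen peroxide, OO (the new phenol oxygen); trimethyl borate, COB(OC)OC (boron of 4 only); n-butyllithium, [Li]CCCC (lithium of 3 only)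
Why: In this directed ortho-metalation the two ring C–H positions are equivalent and each lies between OMOM and OMe, so a single aryllithium forms, and borylation followed by peroxide oxidation (1,2-aryl shift from B to O) places the future 8-oxygen without any regiochemical ambiguity.

**Step 3**
Reactants: 5 2,3,4-trimethoxy-6-(methoxymethoxy)phenol
Product: 6 2-(benzyloxy)-3,4,5-trimethoxy-1-(methoxymethoxy)benzene
Conditions: BnBr (1.2 equiv), K2CO3 (2 equiv), DMF, 50 °C, Ar
Reagents that add atoms: benzyl bromide, BrCc1ccccc1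
Why: Williamson ether synthesis on the only free phenol tags the future 8-oxygen with a group that survives base, acid, I2/DMSO and DMDO and leaves at the end by hydrogenolysis without touching the methyl ethers.

**Step 4**
Reactants: 6 2-(benzyloxy)-3,4,5-trimethoxy-1-(methoxymethoxy)benzene
Product: 7 1-(benzyloxy)-3-bromo-4,5,6-trimethoxy-2-(methoxymethoxy)benzene
Conditions: NBS (1.05 equiv), MeCN, 0 °C, dark
Reagents that add atoms: N-bromosuccinimide, O=C1CCC(=O)N1Br
Why: Electrophilic aromatic bromination can only hit the single C–H of the penta-alkoxy ring, which is far more nucleophilic than the benzyl phenyl ring, and polar, dark conditions suppress radical benzylic bromination.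

**Step 5**
Reactants: 7 1-(benzyloxy)-3-bromo-4,5,6-trimethoxy-2-(methoxymethoxy)benzene; 8 N-methoxy-N-methylacetamide
Product: 11 1-[3-(benzyloxy)-4,5,6-trimethoxy-2-(methoxymethoxy)phenyl]ethan-1-one, via aryllithium 9 (not isolated), via tetrahedral Weinreb adduct 10 (not isolated)
Conditions: n-BuLi (1.1 equiv), THF, −78 °C, 20 min; 8 (1.5 equiv), −78 → 0 °C; aq NH4Cl
Reagents that add atoms: n-butyllithium, [Li]CCCC (lithium of 9 and 10 only)
Why: Bromine–lithium exchange at −78 °C is much faster than deprotonation of the benzylic OCH2, and the Weinreb ketone synthesis stops at the chelated tetrahedral adduct, so the methyl ketone forms without Lewis acid (which would endanger the benzyl ether) and without over-addition.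

**Step 6**
Reactants: 11 1-[3-(benzyloxy)-4,5,6-trimethoxy-2-(methoxymethoxy)phenyl]ethan-1-one
Product: 12 1-[3-(benzyloxy)-2-hydroxy-4,5,6-trimethoxyphenyl]ethan-1-one
Conditions: conc. HCl (cat.), MeOH, 50 °C, 2 h
Reagents that add atoms: none
Why: Acid-catalysed acetal exchange (transacetalisation to methanol) removes only the MOM acetal, helped by formation of the hydrogen-bonded o-hydroxyacetophenone, while the benzyl and methyl ethers are inert.

**Step 7**
Reactants: 12 1-[3-(benzyloxy)-2-hydroxy-4,5,6-trimethoxyphenyl]ethan-1-one; 13 4-methoxybenzaldehyde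
Product: 15 (E)-1-[3-(benzyloxy)-2-hydroxy-4,5,6-trimethoxyphenyl]-3-(4-methoxyphenyl)prop-2-en-1-one, via aldol adduct 14 (not isolated)
Conditions: 13 (1.2 equiv), 50% aq KOH (10 equiv), EtOH, rt, 36 h, N2; then 2 M HCl to pH 3
Reagents that add atoms: none
Why: In this Claisen–Schmidt crossed aldol condensation the methyl ketone is the only enolisable partner and the aldehyde the only good electrophile, and E1cB dehydration of the aldol gives the conjugated, thermodynamically preferred E-chalcone, as is well established for 2'-hydroxy-polymethoxyacetophenones.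

**Step 8**
Reactants: 15 (E)-1-[3-(benzyloxy)-2-hydroxy-4,5,6-trimethoxyphenyl]-3-(4-methoxyphenyl)prop-2-en-1-one
Product: 17 8-(benzyloxy)-5,6,7-trimethoxy-2-(4-methoxyphenyl)-4H-chromen-4-one, via flavanone 16 (not isolated)
Conditions: I2 (10 mol %), DMSO, 120 °C, 3 h
Reagents that add atoms: none
Why: In the I2/DMSO oxidative cyclisation, intramolecular oxa-Michael addition of the 2'-OH closes the pyranone ring, α-iodination and HI loss aromatise it, and DMSO re-oxidises HI, so the medium stays too weakly acidic to cleave the benzyl or 5-methyl ether.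

**Step 9**
Reactants: 17 8-(benzyloxy)-5,6,7-trimethoxy-2-(4-methoxyphenyl)-4H-chromen-4-one
Product: 19 8-(benzyloxy)-3-hydroxy-5,6,7-trimethoxy-2-(4-methoxyphenyl)-4H-chromen-4-one, via flavone 2,3-epoxide 18 (not isolated)
Conditions: DMDO (ca. 0.08 M in acetone, freshly made from Oxone/NaHCO3/acetone, 2.5 equiv), CH2Cl2, 0 °C → rt; then p-TsOH·H2O (cat.), CH2Cl2, rt
Reagents that add atoms: dimethyldioxirane, CC1(C)OO1
Why: DMDO epoxidation of the enol-ether-like C2=C3 bond followed by acid-catalysed epoxide opening (cation stabilised by O1 and the anisyl group) and loss of H-3 gives the flavonol, which avoids the Algar–Flynn–Oyamada reaction that diverts 6'-methoxychalcones to aurones.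

**Step 10**
Reactants: 19 8-(benzyloxy)-3-hydroxy-5,6,7-trimethoxy-2-(4-methoxyphenyl)-4H-chromen-4-one
Product: 20 3,8-dihydroxy-5,6,7-trimethoxy-2-(4-methoxyphenyl)-4H-chromen-4-one
Conditions: H2 (1 atm), 10% Pd/C, EtOAc–MeOH 1:1, rt, 3 h
Reagents that add atoms: none
Why: Catalytic hydrogenolysis cleaves only the benzylic C–O bond under neutral conditions, leaving the four methyl ethers (including the Lewis-acid-labile 5-OMe) and the flavonol C2=C3 bond intact, and the achiral target has no stereocentre to set.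

**Compound list**
1 | 3,4,5-trimethoxyphenol | COc1cc(O)cc(OC)c1OC | starting material
2 | 1,2,3-trimethoxy-5-(methoxymethoxy)benzene | COCOc1cc(OC)c(OC)c(OC)c1 | intermediate
3 | [2,3,4-trimethoxy-6-(methoxymethoxy)phenyl]lithium (not isolated) | [Li]c1c(OCOC)cc(OC)c(OC)c1OC | intermediate
4 | dimethyl [2,3,4-trimethoxy-6-(methoxymethoxy)phenyl]boronate (not isolated) | COCOc1cc(OC)c(OC)c(OC)c1B(OC)OC | intermediate
5 | 2,3,4-trimethoxy-6-(methoxymethoxy)phenol | COCOc1cc(OC)c(OC)c(OC)c1O | intermediate
6 | 2-(benzyloxy)-3,4,5-trimethoxy-1-(methoxymethoxy)benzene | COCOc1cc(OC)c(OC)c(OC)c1OCc1ccccc1 | intermediate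
7 | 1-(benzyloxy)-3-bromo-4,5,6-trimethoxy-2-(methoxymethoxy)benzene | COCOc1c(Br)c(OC)c(OC)c(OC)c1OCc1ccccc1 | intermediate
8 | N-methoxy-N-methylacetamide | CON(C)C(C)=O | starting material
9 | [3-(benzyloxy)-4,5,6-trimethoxy-2-(methoxymethoxy)phenyl]lithium (not isolated) | [Li]c1c(OCOC)c(OCc2ccccc2)c(OC)c(OC)c1OC | intermediate
10 | lithium 1-aryl-1-[methoxy(methyl)amino]ethan-1-olate, tetrahedral Weinreb adduct, racemic (not isolated) | [Li+].CC([O-])(N(C)OC)c1c(OCOC)c(OCc2ccccc2)c(OC)c(OC)c1OC | intermediate
11 | 1-[3-(benzyloxy)-4,5,6-trimethoxy-2-(methoxymethoxy)phenyl]ethan-1-one | CC(=O)c1c(OCOC)c(OCc2ccccc2)c(OC)c(OC)c1OC | intermediate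
12 | 1-[3-(benzyloxy)-2-hydroxy-4,5,6-trimethoxyphenyl]ethan-1-one | CC(=O)c1c(O)c(OCc2ccccc2)c(OC)c(OC)c1OC | intermediate
13 | 4-methoxybenzaldehyde | COc1ccc(C=O)cc1 | starting material
14 | 1-[3-(benzyloxy)-2-hydroxy-4,5,6-trimethoxyphenyl]-3-hydroxy-3-(4-methoxyphenyl)propan-1-one, racemic (not isolated) | COc1ccc(C(O)CC(=O)c2c(O)c(OCc3ccccc3)c(OC)c(OC)c2OC)cc1 | intermediate
15 | (E)-1-[3-(benzyloxy)-2-hydroxy-4,5,6-trimethoxyphenyl]-3-(4-methoxyphenyl)prop-2-en-1-one | COc1ccc(/C=C/C(=O)c2c(O)c(OCc3ccccc3)c(OC)c(OC)c2OC)cc1 | intermediate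
16 | 8-(benzyloxy)-5,6,7-trimethoxy-2-(4-methoxyphenyl)chroman-4-one, racemic (not isolated) | COc1ccc(C2CC(=O)c3c(OC)c(OC)c(OC)c(OCc4ccccc4)c3O2)cc1 | intermediate
17 | 8-(benzyloxy)-5,6,7-trimethoxy-2-(4-methoxyphenyl)-4H-chromen-4-one | COc1ccc(-c2cc(=O)c3c(OC)c(OC)c(OC)c(OCc4ccccc4)c3o2)cc1 | intermediate
18 | 2,3-epoxide of 17, racemic, ring-fused cis (not isolated) | COc1ccc(cc1)C12OC1C(=O)c1c(O2)c(OCc3ccccc3)c(OC)c(OC)c1OC | intermediate
19 | 8-(benzyloxy)-3-hydroxy-5,6,7-trimethoxy-2-(4-methoxyphenyl)-4H-chromen-4-one | COc1ccc(-c2oc3c(OCc4ccccc4)c(OC)c(OC)c(OC)c3c(=O)c2O)cc1 | intermediate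
20 | 3,8-dihydroxy-5,6,7-trimethoxy-2-(4-methoxyphenyl)-4H-chromen-4-one (achiral) | COc1ccc(-c2oc3c(O)c(OC)c(OC)c(OC)c3c(=O)c2O)cc1 | target

**Step count**
Total step count: 10.
Longest linear sequence: 10 steps (1 → 20). Compounds 8 and 13 enter as bought.

**Three steps most likely to fail**

Step 9 (DMDO 3-hydroxylation). The risks are incomplete conversion and over-oxidation of the electron-rich rings or of the benzylic CH2.
The fallback sets out from 17 and comes back at 19. It replaces electrophilic oxygen transfer by carbanion chemistry.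
- LDA in THF at −78 °C removes H-3 to give the 3-lithioflavone F1.
- B(OMe)3 traps it as the dimethyl flavon-3-ylboronate F2.
- H2O2/AcOH in the same pot oxidises the C–B bond to the 3-hydroxyl of 19.

Step 5 (acylation of the di-ortho-substituted aryllithium). The hindered aryllithium may act as a base and enolise the amide, returning the debrominated arene.
The fallback sets out from 7 (through 9) and comes back at 11. It replaces acyl substitution by carbonyl addition followed by oxidation.
- Aryllithium 9 is quenched with the small and more electrophilic acetaldehyde, then with aq NH4Cl, to give the racemic 1-arylethanol F3.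
- Dess–Martin periodinane in CH2Cl2 with NaHCO3 then oxidises this to ketone 11.

Step 2 (lithiation, borylation, oxidation). The 2,6-dialkoxyarylboronate can protodeboronate, and the electron-rich phenol can be over-oxidised by peroxide.
The fallback sets out from 2 (through 3) and comes back at 5. It brings in the oxygen by a carbon-to-oxygen aryl migration.
- Aryllithium 3 is quenched with DMF, then with aq NH4Cl, to give 2,3,4-trimethoxy-6-(methoxymethoxy)benzaldehyde F4.
- Baeyer–Villiger oxidation with mCPBA in NaHCO3-buffered CH2Cl2 gives the aryl formate F5.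
- Catalytic K2CO3 in MeOH cleaves the formate to phenol 5.

**Further compounds**
F1 | step 9 | [8-(benzyloxy)-5,6,7-trimethoxy-2-(4-methoxyphenyl)-4-oxo-4H-chromen-3-yl]lithium | COc1ccc(-c2oc3c(OCc4ccccc4)c(OC)c(OC)c(OC)c3c(=O)c2[Li])cc1
F2 | step 9 | dimethyl [8-(benzyloxy)-5,6,7-trimethoxy-2-(4-methoxyphenyl)-4-oxo-4H-chromen-3-yl]boronate | COc1ccc(-c2oc3c(OCc4ccccc4)c(OC)c(OC)c(OC)c3c(=O)c2B(OC)OC)cc1
F3 | step 5 | 1-[3-(benzyloxy)-4,5,6-trimethoxy-2-(methoxymethoxy)phenyl]ethan-1-ol (racemic) | CC(O)c1c(OCOC)c(OCc2ccccc2)c(OC)c(OC)c1OC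
F4 | step 2 | 2,3,4-trimethoxy-6-(methoxymethoxy)benzaldehyde | COCOc1cc(OC)c(OC)c(OC)c1C=O
F5 | step 2 | 2,3,4-trimethoxy-6-(methoxymethoxy)phenyl formate | COCOc1cc(OC)c(OC)c(OC)c1OC=O
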